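## Retrosynthetic overview

1. Feature: in the cyclohexenone ring, the oxygens on C1 and C4 sit at either end of the C2=C3 double bond in a polarity-mismatched 1,4 pattern, and O-4 and O-6 lie on the same face. Linking O-4 to C1 through a one-carbon carbonyl bridge turns this array into a 2-oxabicyclo[2.2.2]oct-5-en-3-one.
2. The C1 ketone is revealed late from a C1 α-hydroxy acid by oxidative loss of CO2. O-6 comes from an acetyl group by Baeyer–Villiger oxidation with retention.
3. The bicyclic lactone is cut at C4–C5 and C1–C6 into 6-[(Z)-heptadec-10-enyl]-3-hydroxy-2-pyrone (diene) and methyl vinyl ketone (dienophile).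
4. The pyrone comes from (Z)-2,5-dioxodocos-15-enoic acid by enol-lactonisation. That acid comes from the vinyl ketone of cis-vaccenic acid and ethyl 1,3-dithiane-2-carboxylate, used as a glyoxylate acyl-anion equivalent.
5. Ring order: the pyrone ring forms in step 6 and the carbocycle in step 8, which gives the bicycle. The lactone ring is opened in step 11 and its carbonyl carbon is expelled in step 14.

Key step: step 8

Assumption: the sense of induction of the cinchona catalyst on a 6-alkylated hydroxypyrone cannot be derived with certainty. The quinidine- and quinine-derived pseudoenantiomers give mirror-image cycloadducts; the one that leads to 15 is identified by the configurational assignment of the cycloadduct.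

## Route

Step 1
Reactants: 1 cis-vaccenic acid [(Z)-octadec-11-enoic acid]
Product: 3 (Z)-N-methoxy-N-methyloctadec-11-enamide, via acyl imidazolide 2 (not isolated)
Conditions: CDI, CH2Cl2, rt; then MeNH(OMe)·HCl, rt
Reagents that add atoms: N,O-dimethylhydroxylamine hydrochloride CNOC.Cl; 1,1'-carbonyldiimidazole O=C(n1ccnc1)n1ccnc1 (imidazolyl group of 2 only)
Why: Weinreb amide formation through the acyl imidazolide runs under near-neutral conditions that leave the Z-alkene untouched.

Step 2
Reactants: 3 (Z)-N-methoxy-N-methyloctadec-11-enamide; 4 vinylmagnesium bromide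
Product: 6 (Z)-icosa-1,13-dien-3-one, via magnesium chelate 5 (not isolated)
Conditions: THF, −78 → 0 °C; inverse quench into 1 M HCl, 0 °C
Reagents that add atoms: none
Why: In this Weinreb ketone synthesis the five-membered chelate 5 persists until the quench and so stops the reaction at mono-addition, and pouring into cold acid protonates the released MeNH(OMe) before it can add to the new enone.

Step 3
Reactants: 6 (Z)-icosa-1,13-dien-3-one; 7 ethyl 1,3-dithiane-2-carboxylate
Product: 8 ethyl 2-[(Z)-3-oxoicos-13-en-1-yl]-1,3-dithiane-2-carboxylate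
Conditions: KOt-Bu (10 mol %), THF, −20 → 0 °C
Reagents that add atoms: none
Why: This is a Michael addition of a soft, sulfur- and ester-stabilised carbanion to an unhindered vinyl ketone, in which the more basic product enolate is reprotonated by fresh 7 so that catalytic base suffices; it is preferred to a Stetter reaction of ethyl glyoxylate, whose ester-stabilised acyl-anion intermediate is a weak nucleophile.

Step 4
Reactants: 8 ethyl 2-[(Z)-3-oxoicos-13-en-1-yl]-1,3-dithiane-2-carboxylate
Product: 9 ethyl (Z)-2,5-dioxodocos-15-enoate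
Conditions: PhI(OCOCF3)2, MeCN/H2O (9:1), 0 °C
Reagents that add atoms: water O
Why: In this oxidative dethioacetalisation the trivalent-iodine reagent attacks sulfur much faster than an isolated dialkyl alkene, and water supplies the C2 carbonyl oxygen.

Step 5
Reactants: 9 ethyl (Z)-2,5-dioxodocos-15-enoate
Product: 11 (Z)-2,5-dioxodocos-15-enoic acid, via lithium carboxylate 10 (not isolated)
Conditions: LiOH (1.05 equiv), THF/H2O, 0 °C; then 1 M HCl
Reagents that add atoms: lithium hydroxide [Li+].[OH-]
Why: Saponification of the strongly activated α-keto ester should be complete within minutes at 0 °C with one equivalent of hydroxide, before the intramolecular aldol reaction of the 1,4-diketone can begin.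

Step 6
Reactants: 11 (Z)-2,5-dioxodocos-15-enoic acid
Product: 12 6-[(Z)-heptadec-10-en-1-yl]-2-oxo-2H-pyran-3-yl acetate
Conditions: Ac2O, NaOAc, 90 °C
Reagents that add atoms: acetic anhydride CC(=O)OC(C)=O
Why: This is an enol-lactonisation of a δ-keto acid by carboxyl activation with Ac2O, in which the C5 oxygen closes the six-membered ring and the C2 ketone is trapped as its enol acetate, so the weakly basic medium and the capped C2 oxygen block the acid-catalysed Paal–Knorr path to the isomeric 5-alkyl-2-furoic acid.

Step 7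
Reactants: 12 6-[(Z)-heptadec-10-en-1-yl]-2-oxo-2H-pyran-3-yl acetate
Product: 13 6-[(Z)-heptadec-10-en-1-yl]-3-hydroxy-2H-pyran-2-one
Conditions: HCl (cat.), MeOH, rt
Reagents that add atoms: none
Why: Acid-catalysed transesterification removes the reactive enol acetate and spares the conjugated pyrone lactone, in line with the acid deacetylation used for 3-acetoxy-2-pyrone carboxylic acids.

Step 8
Reactants: 13 6-[(Z)-heptadec-10-en-1-yl]-3-hydroxy-2H-pyran-2-one; 14 methyl vinyl ketone
Product: 15 (1R,4S,8S)-8-acetyl-1-[(Z)-heptadec-10-en-1-yl]-4-hydroxy-2-oxabicyclo[2.2.2]oct-5-en-3-one (exo adduct, acetyl syn to the O2–C3 bridge)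
Conditions: quinidine- or quinine-derived 9-(phenanthren-9-yloxy)cinchonan-6'-ol (10 mol %, pseudoenantiomer giving 1R,4S,8S), 14 (3 equiv), Et2O, 0 °C → rt
Reagents that add atoms: none
Why: The quinuclidine nitrogen deprotonates the 3-OH of 13, and the resulting ion-paired oxidopyrone, a HOMO-raised dienolate, combines with the enone held by the 6'-OH hydrogen bond, either in one suprafacial [4+2] event or as a vinylogous Michael addition followed by aldol closure. The closest known reaction type is the amine- and cinchona-catalysed Diels–Alder reaction of 3-hydroxy-2-pyrones with enones and acrylates, and the alkyl group on the bond-forming pyrone C6 is the only extension. The single new ring, the six-membered carbocycle, closes through pyrone C6–CH2 and pyrone C3–CH(Ac), which in the stepwise picture is a 6-(enolexo)-exo-trig aldol onto the α-keto lactone. The largest dienolate coefficient lies at C6, para to the oxido group, so this carbon takes the enone CH2 and the acetyl-bearing carbon ends next to the carbinol bridgehead, which makes the ortho regiochemistry substrate-secured. Bridgeheads C1 and C4 are set together by the pyrone face that the catalyst leaves open, and C8 is set by placing the acetyl group over the O–C(=O) bridge, which the hydrogen bond must enforce against the usual endo bias. Exo and facial selectivity therefore depend on the catalyst, whereas aromatisation is excluded by the quaternary oxygen-bearing bridgehead and CO2 extrusion is avoided by staying at or below room temperature.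

Step 9
Reactants: 15 exo adduct
Product: 16 (1R,4S,8S)-8-acetyl-1-[(Z)-heptadec-10-en-1-yl]-4-(trimethylsilyloxy)-2-oxabicyclo[2.2.2]oct-5-en-3-one
Conditions: N-(trimethylsilyl)imidazole, CH2Cl2, 0 °C → rt
Reagents that add atoms: N-(trimethylsilyl)imidazole C[Si](C)(C)n1ccnc1
Why: O-silylation of the exposed bridgehead carbinol needs no added base, blocks retro-aldol cleavage of the β-hydroxy ketone, keeps the hydroxyl from consuming the silyl peroxide of step 10, and touches no stereocentre.

Step 10
Reactants: 16 TMS-protected adduct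
Product: 17 (1R,4S,8S)-1-[(Z)-heptadec-10-en-1-yl]-3-oxo-4-(trimethylsilyloxy)-2-oxabicyclo[2.2.2]oct-5-en-8-yl acetate
Conditions: Me3SiOOSiMe3 (3 equiv), Me3SiOTf (10 mol %), CH2Cl2, −40 → −20 °C
Reagents that add atoms: bis(trimethylsilyl) peroxide C[Si](C)(C)OO[Si](C)(C)C
Why: In this Baeyer–Villiger oxidation the silyl peroxide adds to the silyl-activated ketone and the secondary C8 migrates in preference to methyl with retention of configuration, while the reagent carries no electrophilic peracid oxygen and so should spare both alkenes.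

Step 11
Reactants: 17 bicyclic acetate
Product: 18 methyl (1S,4R,6S)-4-[(Z)-heptadec-10-en-1-yl]-1,4,6-trihydroxycyclohex-2-ene-1-carboxylate
Conditions: K2CO3 (cat.), MeOH, 0 °C → rt
Reagents that add atoms: methanol CO
Why: Zemplén-type methanolysis should cleave the strained bridged lactone, the acetate and the TMS ether in one operation; this is chosen because the lactone would not survive a selective deacetylation, and since only acyl–O and Si–O bonds break all three stereocentres are kept.

Step 12
Reactants: 18 triol ester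
Product: 19 methyl (1S,4R,6S)-6-(tert-butyldimethylsilyloxy)-4-[(Z)-heptadec-10-en-1-yl]-1,4-dihydroxycyclohex-2-ene-1-carboxylate
Conditions: TBSCl, imidazole, DMF, rt
Reagents that add atoms: tert-butyldimethylsilyl chloride CC(C)(C)[Si](C)(C)Cl
Why: This silylation is chemoselective because only the C6 hydroxyl is secondary and the two tertiary carbinols are inert to TBSCl/imidazole, and it masks the C1/C6 glycol against the cleavage reagent of step 14.

Step 13
Reactants: 19 silyl ether ester
Product: 21 (1S,4R,6S)-6-(tert-butyldimethylsilyloxy)-4-[(Z)-heptadec-10-en-1-yl]-1,4-dihydroxycyclohex-2-ene-1-carboxylic acid, via lithium carboxylate 20 (not isolated)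
Conditions: LiOH, THF/MeOH/H2O, rt; then 1 M HCl to pH 4, 0 °C
Reagents that add atoms: lithium hydroxide [Li+].[OH-]
Why: Saponification of the α-hydroxy ester leaves the TBS ether intact, and the cold, mild acidification avoids both re-closure to the strained lactone and ionisation of the tertiary allylic alcohol.

Step 14
Reactants: 21 α-hydroxy acid
Product: 22 (4R,6S)-6-(tert-butyldimethylsilyloxy)-4-[(Z)-heptadec-10-en-1-yl]-4-hydroxycyclohex-2-en-1-one
Conditions: Pb(OAc)4, CH2Cl2, 0 °C
Reagents that add atoms: none
Why: In this oxidative decarboxylation, tetravalent lead binds the C1 hydroxyl and the carboxyl group and the chelate fragments to the ketone, CO2 and divalent lead, while the silylated O-6 rules out glycol cleavage and the alkenes, the C4 carbinol and both stereocentres are untouched at 0 °C.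

Step 15
Reactants: 22 silyl-protected enone
Product: 23 (4R,6S)-4-[(Z)-heptadec-10-en-1-yl]-4,6-dihydroxycyclohex-2-en-1-one (target)
Conditions: HF·pyridine, THF, 0 °C
Reagents that add atoms: none
Why: Fluoride-driven desilylation in a mildly acidic, buffered medium avoids the basic conditions that would epimerise C6 through the enediol or start dehydration to the cross-conjugated dienone.

## Compound list

1 | cis-vaccenic acid | CCCCCC/C=C\CCCCCCCCCC(=O)O | starting material
2 | (Z)-1-(imidazol-1-yl)octadec-11-en-1-one | CCCCCC/C=C\CCCCCCCCCC(=O)n1ccnc1 | intermediate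
3 | (Z)-N-methoxy-N-methyloctadec-11-enamide | CCCCCC/C=C\CCCCCCCCCC(=O)N(C)OC | intermediate
4 | vinylmagnesium bromide | C=C[Mg]Br | starting material
5 | bromomagnesium alkoxide of the tetrahedral adduct of 3 and 4 | CCCCCC/C=C\CCCCCCCCCC(O[Mg]Br)(C=C)N(C)OC | intermediate
6 | (Z)-icosa-1,13-dien-3-one | CCCCCC/C=C\CCCCCCCCCC(=O)C=C | intermediate
7 | ethyl 1,3-dithiane-2-carboxylate | CCOC(=O)C1SCCCS1 | starting material
8 | ethyl 2-[(Z)-3-oxoicos-13-en-1-yl]-1,3-dithiane-2-carboxylate | CCCCCC/C=C\CCCCCCCCCC(=O)CCC1(SCCCS1)C(=O)OCC | intermediate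
9 | ethyl (Z)-2,5-dioxodocos-15-enoate | CCCCCC/C=C\CCCCCCCCCC(=O)CCC(=O)C(=O)OCC | intermediate
10 | lithium (Z)-2,5-dioxodocos-15-enoate | CCCCCC/C=C\CCCCCCCCCC(=O)CCC(=O)C(=O)[O-].[Li+] | intermediate
11 | (Z)-2,5-dioxodocos-15-enoic acid | CCCCCC/C=C\CCCCCCCCCC(=O)CCC(=O)C(=O)O | intermediate
12 | 6-[(Z)-heptadec-10-en-1-yl]-2-oxo-2H-pyran-3-yl acetate | CCCCCC/C=C\CCCCCCCCCC1=CC=C(OC(C)=O)C(=O)O1 | intermediate
13 | 6-[(Z)-heptadec-10-en-1-yl]-3-hydroxy-2H-pyran-2-one | CCCCCC/C=C\CCCCCCCCCC1=CC=C(O)C(=O)O1 | intermediate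
14 | methyl vinyl ketone | CC(=O)C=C | starting material
15 | (1R,4S,8S)-8-acetyl-1-[(Z)-heptadec-10-en-1-yl]-4-hydroxy-2-oxabicyclo[2.2.2]oct-5-en-3-one | CCCCCC/C=C\CCCCCCCCC[C@@]12C=C[C@@](O)(C(=O)O1)[C@@H](C(C)=O)C2 | intermediate
16 | (1R,4S,8S)-8-acetyl-1-[(Z)-heptadec-10-en-1-yl]-4-(trimethylsilyloxy)-2-oxabicyclo[2.2.2]oct-5-en-3-one | CCCCCC/C=C\CCCCCCCCC[C@@]12C=C[C@@](O[Si](C)(C)C)(C(=O)O1)[C@@H](C(C)=O)C2 | intermediate
17 | (1R,4S,8S)-1-[(Z)-heptadec-10-en-1-yl]-3-oxo-4-(trimethylsilyloxy)-2-oxabicyclo[2.2.2]oct-5-en-8-yl acetate | CCCCCC/C=C\CCCCCCCCC[C@@]12C=C[C@@](O[Si](C)(C)C)(C(=O)O1)[C@@H](OC(C)=O)C2 | intermediate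
18 | methyl (1S,4R,6S)-4-[(Z)-heptadec-10-en-1-yl]-1,4,6-trihydroxycyclohex-2-ene-1-carboxylate | CCCCCC/C=C\CCCCCCCCC[C@]1(O)C=C[C@@](O)(C(=O)OC)[C@@H](O)C1 | intermediate
19 | methyl (1S,4R,6S)-6-(tert-butyldimethylsilyloxy)-4-[(Z)-heptadec-10-en-1-yl]-1,4-dihydroxycyclohex-2-ene-1-carboxylate | CCCCCC/C=C\CCCCCCCCC[C@]1(O)C=C[C@@](O)(C(=O)OC)[C@@H](O[Si](C)(C)C(C)(C)C)C1 | intermediate
20 | lithium salt of acid 21 | CCCCCC/C=C\CCCCCCCCC[C@]1(O)C=C[C@@](O)(C(=O)[O-])[C@@H](O[Si](C)(C)C(C)(C)C)C1.[Li+] | intermediate
21 | (1S,4R,6S)-6-(tert-butyldimethylsilyloxy)-4-[(Z)-heptadec-10-en-1-yl]-1,4-dihydroxycyclohex-2-ene-1-carboxylic acid | CCCCCC/C=C\CCCCCCCCC[C@]1(O)C=C[C@@](O)(C(=O)O)[C@@H](O[Si](C)(C)C(C)(C)C)C1 | intermediate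
22 | (4R,6S)-6-(tert-butyldimethylsilyloxy)-4-[(Z)-heptadec-10-en-1-yl]-4-hydroxycyclohex-2-en-1-one | CCCCCC/C=C\CCCCCCCCC[C@]1(O)C=CC(=O)[C@@H](O[Si](C)(C)C(C)(C)C)C1 | intermediate
23 | (4R,6S)-4-[(Z)-heptadec-10-en-1-yl]-4,6-dihydroxycyclohex-2-en-1-one | CCCCCC/C=C\CCCCCCCCC[C@]1(O)C=CC(=O)[C@@H](O)C1 | target

## Step count and risks

Total step count: 15. Longest linear sequence: 15 steps, from 1 to 23.

**Step 8 (cycloaddition).** The intrinsic endo preference of the oxidopyrone–enone pair may override the catalyst, so that the acetyl group is placed under the C5=C6 bridge. The extra alkyl group at the bond-forming carbon may also erode facial control.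

The fallback accepts the endo mode and corrects C6 later. It sets out from 13 and 14.
- A 9-thiourea cinchona catalyst of the matching series, a class that favours the endo mode in this reaction type, should give the endo adduct F1.
- The operations of steps 9 to 11 then lead through the TMS ether F2 and the endo acetate F3 to the 6-epi triol ester F4.
- Mitsunobu inversion of the only secondary hydroxyl (4-nitrobenzoic acid, PPh3, DIAD, THF) gives the inverted 4-nitrobenzoate F5. The cis-disposed C1 hydroxyl cannot displace the activated oxygen from the rear.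
- Methanolysis with K2CO3 in MeOH returns the route at 18.

**Step 10 (Baeyer–Villiger oxidation).** Peroxide addition to the hindered, inductively deactivated ketone may be too slow at the low temperature required. Forcing the reaction risks Lewis-acid ionisation of the tertiary allylic lactone C–O bond.

The fallback masks the chain alkene so that a true peracid can be used. It sets out from 16.
- One equivalent of pyridinium tribromide in CH2Cl2 at −78 °C adds anti to the electron-rich chain alkene and gives the chain dibromide F6. The ring alkene is flanked by two oxygenated quaternary carbons and should not compete.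
- Buffered CF3CO3H (urea–hydrogen peroxide, (CF3CO)2O, Na2HPO4, CH2Cl2, 0 °C) gives the dibromo acetate F7.
- Stereospecific anti debromination with Zn dust in THF/AcOH restores the Z-alkene and returns the route at 17.

**Step 6 (pyrone formation).** Dehydration may be diverted through the C2 enol oxygen into the Paal–Knorr manifold, or the activated α-keto acid may lose CO or CO2 on heating.

The fallback closes the lactone while C2 is still masked, so no 1,4-diketone is present. It sets out from 8.
- KOH in aqueous EtOH at 50 °C gives the dithiane keto acid F8.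
- Ac2O/NaOAc at 90 °C gives the spiro dithiane enol lactone F9.
- PhI(OCOCF3)2 in NaHCO3-buffered aqueous MeCN at 0 °C unmasks the pyran-2,3-dione F10, which tautomerises in the flask and returns the route at 13.

## Further compounds

F1 | step 8 | (1R,4S,8R)-8-acetyl-1-[(Z)-heptadec-10-en-1-yl]-4-hydroxy-2-oxabicyclo[2.2.2]oct-5-en-3-one (endo adduct) | CCCCCC/C=C\CCCCCCCCC[C@@]12C=C[C@@](O)(C(=O)O1)[C@H](C(C)=O)C2
F2 | step 8 | 4-O-trimethylsilyl ether of F1 | CCCCCC/C=C\CCCCCCCCC[C@@]12C=C[C@@](O[Si](C)(C)C)(C(=O)O1)[C@H](C(C)=O)C2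
F3 | step 8 | (1R,4S,8R)-1-[(Z)-heptadec-10-en-1-yl]-3-oxo-4-(trimethylsilyloxy)-2-oxabicyclo[2.2.2]oct-5-en-8-yl acetate | CCCCCC/C=C\CCCCCCCCC[C@@]12C=C[C@@](O[Si](C)(C)C)(C(=O)O1)[C@H](OC(C)=O)C2
F4 | step 8 | methyl (1S,4R,6R)-4-[(Z)-heptadec-10-en-1-yl]-1,4,6-trihydroxycyclohex-2-ene-1-carboxylate | CCCCCC/C=C\CCCCCCCCC[C@]1(O)C=C[C@@](O)(C(=O)OC)[C@H](O)C1
F5 | step 8 | methyl (1S,4R,6S)-4-[(Z)-heptadec-10-en-1-yl]-1,4-dihydroxy-6-(4-nitrobenzoyloxy)cyclohex-2-ene-1-carboxylate | CCCCCC/C=C\CCCCCCCCC[C@]1(O)C=C[C@@](O)(C(=O)OC)[C@@H](OC(=O)c2ccc(cc2)[N+](=O)[O-])C1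
F6 | step 10 | 10',11'-dibromide of 16 (anti addition, both side-chain diastereomers) | CCCCCCC(Br)C(Br)CCCCCCCCC[C@@]12C=C[C@@](O[Si](C)(C)C)(C(=O)O1)[C@@H](C(C)=O)C2
F7 | step 10 | 10',11'-dibromide of 17 (both side-chain diastereomers) | CCCCCCC(Br)C(Br)CCCCCCCCC[C@@]12C=C[C@@](O[Si](C)(C)C)(C(=O)O1)[C@@H](OC(C)=O)C2
F8 | step 6 | 2-[(Z)-3-oxoicos-13-en-1-yl]-1,3-dithiane-2-carboxylic acid | CCCCCC/C=C\CCCCCCCCCC(=O)CCC1(SCCCS1)C(=O)O
F9 | step 6 | 9-[(Z)-heptadec-10-en-1-yl]-8-oxa-1,5-dithiaspiro[5.5]undec-9-en-7-one | CCCCCC/C=C\CCCCCCCCCC1=CCC2(SCCCS2)C(=O)O1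
F10 | step 6 | 6-[(Z)-heptadec-10-en-1-yl]-2H-pyran-2,3(4H)-dione | CCCCCC/C=C\CCCCCCCCCC1=CCC(=O)C(=O)O1
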